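**Retrosynthetic overview**

1. In the target, the ester carbon on C1 of ring A and the hydroxyl on C2' of ring B both sit ortho to the bridging ether oxygen (C6–O–C1'). Joining them gives a seven-membered depsidone lactone, so the target is treated as the methanolysis product of that lactone, which also leaves O2' free and O1' as the ether.
2. The lactone is disconnected by a Baeyer–Villiger ring expansion to a xanthone: oxygen is inserted between the carbonyl carbon C9 and the ring B carbon C8a of 5,8-dimethoxy-1,3-bis(tosyloxy)xanthone.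
3. The xanthone comes from phloroglucinol and 2-hydroxy-3,6-dimethoxybenzoic acid in P2O5–MeSO3H; the acid comes from 2,5-dimethoxyphenol by ortho-formylation and oxidation.
4. The prenyl group enters last at C5', by bromination para to the freed C2' hydroxyl and Stille coupling. The tosylates keep ring A from migrating and from being brominated, and are removed at the end.
5. Ring order: rings A and B are bought as arenes; the pyranone ring closes in step 3, is expanded to the lactone in step 5 and is opened in step 6.

Key step: step 5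

Remark: ring A is the benzoate ring (C1 CO2Me, C2 and C4 oxygens, C6 ether oxygen) and ring B the ring that ends up prenylated (C1' ether oxygen, C2' OH, C3' and C6' OMe, C5' prenyl); tricyclic compounds carry xanthone or dibenzodioxepine numbering, Ts is 4-methylphenylsulfonyl, and no compound in the route has a stereocentre.

**Route**

Step 1
Reactants: 1 2,5-dimethoxyphenol
Product: 3 2-hydroxy-3,6-dimethoxybenzaldehyde, via salicyl alcohol 2 (not isolated)
Conditions: MgCl2, Et3N, (CH2O)n, MeCN, reflux; then 1 M HCl
Reagents that add atoms: paraformaldehyde (source of formaldehyde), C=O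
Why: Casnati–Skattebøl ortho-formylation, in which the magnesium phenoxide delivers formaldehyde only to the one free ortho carbon (between OH and the C5 methoxy group) and a second formaldehyde oxidises the resulting salicyl alcohol to the aldehyde by hydride transfer.

Step 2
Reactants: 3 2-hydroxy-3,6-dimethoxybenzaldehyde
Product: 4 2-hydroxy-3,6-dimethoxybenzoic acid
Conditions: NaClO2, NaH2PO4, 2-methyl-2-butene, t-BuOH–H2O, rt
Reagents that add atoms: sodium chlorite, [Na+].[O-]Cl=O
Why: Pinnick oxidation of the aldehyde to the acid under buffered conditions, with 2-methyl-2-butene trapping the hypochlorous acid so that the electron-rich phenol ring should not be chlorinated.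

Step 3
Reactants: 4 2-hydroxy-3,6-dimethoxybenzoic acid; 5 phloroglucinol
Product: 7 1,3-dihydroxy-5,8-dimethoxy-9H-xanthen-9-one, via benzophenone 6 (not isolated)
Conditions: P2O5–MeSO3H, 80 °C; then ice–water
Reagents that add atoms: none
Why: Grover–Shah–Shah xanthone synthesis, in which Friedel–Crafts acylation of phloroglucinol by the acylium ion of 4 gives benzophenone 6 and its ortho,ortho'-dihydroxy pair cyclodehydrates to the pyranone; the symmetry of phloroglucinol and the single ortho hydroxyl of 4 allow only one constitution.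

Step 4
Reactants: 7 1,3-dihydroxy-5,8-dimethoxy-9H-xanthen-9-one
Product: 9 5,8-dimethoxy-9-oxo-9H-xanthene-1,3-diyl bis(4-methylbenzenesulfonate), via xanthone monotosylate 8 (not isolated)
Conditions: TsCl (3 equiv), K2CO3, acetone, reflux
Reagents that add atoms: 4-methylbenzenesulfonyl chloride, Cc1ccc(cc1)S(=O)(=O)Cl
Why: O-sulfonylation of phenols, in which the free C3 hydroxyl reacts first and the hydrogen-bonded C1 hydroxyl should follow at reflux with excess sulfonyl chloride.

Step 5
Reactants: 9 5,8-dimethoxy-9-oxo-9H-xanthene-1,3-diyl bis(4-methylbenzenesulfonate)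
Product: 11 6,9-dimethoxy-11-oxo-11H-dibenzo[b,e][1,4]dioxepine-1,3-diyl bis(4-methylbenzenesulfonate), via Criegee adduct 10 (not isolated)
Conditions: (CF3CO)2O, H2O2·urea, CF3CO2H–CH2Cl2, 0 °C → rt
Reagents that add atoms: trifluoroperacetic acid, OOC(=O)C(F)(F)F, made in the flask from trifluoroacetic anhydride, O=C(OC(=O)C(F)(F)F)C(F)(F)F, and urea–hydrogen peroxide, OO.NC(N)=O
Why: Proposed new method: in the acidic medium the xanthone carbonyl is activated by protonation, CF3CO3H adds at C9 to give Criegee adduct 10, and the ring B carbon C8a (C2' of the target) shifts from C9 to the neighbouring peroxide oxygen as trifluoroacetate leaves, which is a Baeyer–Villiger oxidation. The closest known reaction type is the CF3CO3H Baeyer–Villiger oxidation of benzophenones and fluorenones to aryl benzoates and dibenzopyranones; a xanthone carbonyl, being a vinylogous carbonate, has not been shown to react this way, which is why the acid medium is used to speed both the addition and the loss of trifluoroacetate. The seven-membered dibenzo[b,e][1,4]dioxepin-11-one ring is not closed by a cyclisation but arises by ring expansion of the six-membered pyranone through this 1,2-aryl shift. No stereocentre is formed. The step needs migration of C8a and not of the ring A carbon C9a: C8a has an ortho methoxy group and the ortho ring oxygen on an electron-rich ring, whereas C9a lies ortho and para to sulfonyloxy groups, which make it the poorer migrating carbon and also shield ring A from arene oxidation.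

Step 6
Reactants: 11 6,9-dimethoxy-11-oxo-11H-dibenzo[b,e][1,4]dioxepine-1,3-diyl bis(4-methylbenzenesulfonate)
Product: 12 methyl 6-(2-hydroxy-3,6-dimethoxyphenoxy)-2,4-bis(tosyloxy)benzoate
Conditions: NaOMe (1.1 equiv), MeOH–THF, 0 °C; then 1 M HCl
Reagents that add atoms: sodium methoxide, [Na+].[O-]C
Why: Base-mediated transesterification (lactone methanolysis), in which methoxide should attack the single acyl carbon of the strained aryl lactone faster than the sulfur of the tosylates at 0 °C, placing CO2Me on ring A and the free hydroxyl on C2'; ring B is still symmetric here, so a shift of ring A between O1' and O2' would change nothing.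

Step 7
Reactants: 12 methyl 6-(2-hydroxy-3,6-dimethoxyphenoxy)-2,4-bis(tosyloxy)benzoate
Product: 13 methyl 6-(5-bromo-2-hydroxy-3,6-dimethoxyphenoxy)-2,4-bis(tosyloxy)benzoate (bromine on C5', para to the C2' hydroxyl)
Conditions: NBS (1.0 equiv), CH2Cl2, −20 → 0 °C
Reagents that add atoms: N-bromosuccinimide, O=C1CCC(=O)N1Br
Why: Electrophilic aromatic bromination directed by the free C2' hydroxyl to C5', its only open ortho or para position, while ring A is deactivated by the ester and two sulfonyloxy groups.

Step 8
Reactants: 13 methyl 6-(5-bromo-2-hydroxy-3,6-dimethoxyphenoxy)-2,4-bis(tosyloxy)benzoate; 14 tributyl(3-methylbut-2-en-1-yl)stannane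
Product: 15 methyl 6-[2-hydroxy-3,6-dimethoxy-5-(3-methylbut-2-en-1-yl)phenoxy]-2,4-bis(tosyloxy)benzoate
Conditions: Pd(PPh3)4 (10 mol %), toluene, 110 °C
Reagents that add atoms: none
Why: Stille cross-coupling, in which zerovalent palladium inserts into the C5'–Br bond and transmetalation from tin followed by reductive elimination at the primary allyl terminus should give the linear prenyl arene; aryl tosylates are inert to Pd(PPh3)4 and no base is present to ionise the phenol.

Step 9
Reactants: 15 methyl 6-[2-hydroxy-3,6-dimethoxy-5-(3-methylbut-2-en-1-yl)phenoxy]-2,4-bis(tosyloxy)benzoate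
Product: 17 methyl 2,4-dihydroxy-6-[2-hydroxy-3,6-dimethoxy-5-(3-methylbut-2-en-1-yl)phenoxy]benzoate, via aryl monotosylate 16 (not isolated)
Conditions: NaOMe (excess), MeOH, 0 °C → rt; then dilute HCl, 0 °C
Reagents that add atoms: none
Why: Nucleophilic S–O cleavage of aryl sulfonates by methoxide (sulfonyl transfer), favoured because both departing phenoxides are conjugated to the ester (the less hindered C4 tosylate is expected to go first), while the methyl ester is kept because its exchange with methoxide is degenerate.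

**Compound list**

1 | 2,5-dimethoxyphenol | COc1ccc(OC)c(O)c1 | starting material
2 | 2-(hydroxymethyl)-3,6-dimethoxyphenol, the salicyl alcohol formed in the flask in step 1 | OCc1c(O)c(OC)ccc1OC | intermediate
3 | 2-hydroxy-3,6-dimethoxybenzaldehyde | O=Cc1c(O)c(OC)ccc1OC | intermediate
4 | 2-hydroxy-3,6-dimethoxybenzoic acid | OC(=O)c1c(O)c(OC)ccc1OC | intermediate
5 | phloroglucinol (benzene-1,3,5-triol) | Oc1cc(O)cc(O)c1 | starting material
6 | (2-hydroxy-3,6-dimethoxyphenyl)(2,4,6-trihydroxyphenyl)methanone, the benzophenone formed in the flask in step 3 | O=C(c1c(O)cc(O)cc1O)c1c(O)c(OC)ccc1OC | intermediate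
7 | 1,3-dihydroxy-5,8-dimethoxy-9H-xanthen-9-one | O=C1c2c(O)cc(O)cc2Oc2c1c(OC)ccc2OC | intermediate
8 | 1-hydroxy-5,8-dimethoxy-9-oxo-9H-xanthen-3-yl 4-methylbenzenesulfonate, the monotosylate formed in the flask in step 4 | O=C1c2c(O)cc(OS(=O)(=O)c3ccc(C)cc3)cc2Oc2c1c(OC)ccc2OC | intermediate
9 | 5,8-dimethoxy-9-oxo-9H-xanthene-1,3-diyl bis(4-methylbenzenesulfonate) | O=C1c2c(OS(=O)(=O)c3ccc(C)cc3)cc(OS(=O)(=O)c3ccc(C)cc3)cc2Oc2c1c(OC)ccc2OC | intermediate
10 | 9-hydroxy-5,8-dimethoxy-9-(trifluoroacetylperoxy)-9H-xanthene-1,3-diyl bis(4-methylbenzenesulfonate), the Criegee adduct formed in the flask in step 5 | OC1(OOC(=O)C(F)(F)F)c2c(OS(=O)(=O)c3ccc(C)cc3)cc(OS(=O)(=O)c3ccc(C)cc3)cc2Oc2c1c(OC)ccc2OC | intermediate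
11 | 6,9-dimethoxy-11-oxo-11H-dibenzo[b,e][1,4]dioxepine-1,3-diyl bis(4-methylbenzenesulfonate) | O=C1Oc2c(OC)ccc(OC)c2Oc2cc(OS(=O)(=O)c3ccc(C)cc3)cc(OS(=O)(=O)c3ccc(C)cc3)c21 | intermediate
12 | methyl 6-(2-hydroxy-3,6-dimethoxyphenoxy)-2,4-bis(tosyloxy)benzoate | COC(=O)c1c(OS(=O)(=O)c2ccc(C)cc2)cc(OS(=O)(=O)c2ccc(C)cc2)cc1Oc1c(O)c(OC)ccc1OC | intermediate
13 | methyl 6-(5-bromo-2-hydroxy-3,6-dimethoxyphenoxy)-2,4-bis(tosyloxy)benzoate | COC(=O)c1c(OS(=O)(=O)c2ccc(C)cc2)cc(OS(=O)(=O)c2ccc(C)cc2)cc1Oc1c(O)c(OC)cc(Br)c1OC | intermediate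
14 | tributyl(3-methylbut-2-en-1-yl)stannane | CCCC[Sn](CCCC)(CCCC)CC=C(C)C | starting material
15 | methyl 6-[2-hydroxy-3,6-dimethoxy-5-(3-methylbut-2-en-1-yl)phenoxy]-2,4-bis(tosyloxy)benzoate | COC(=O)c1c(OS(=O)(=O)c2ccc(C)cc2)cc(OS(=O)(=O)c2ccc(C)cc2)cc1Oc1c(O)c(OC)cc(CC=C(C)C)c1OC | intermediate
16 | methyl 4-hydroxy-6-[2-hydroxy-3,6-dimethoxy-5-(3-methylbut-2-en-1-yl)phenoxy]-2-(tosyloxy)benzoate, the monotosylate formed in the flask in step 9 | COC(=O)c1c(OS(=O)(=O)c2ccc(C)cc2)cc(O)cc1Oc1c(O)c(OC)cc(CC=C(C)C)c1OC | intermediate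
17 | methyl 2,4-dihydroxy-6-[2-hydroxy-3,6-dimethoxy-5-(3-methylbut-2-en-1-yl)phenoxy]benzoate | COC(=O)c1c(O)cc(O)cc1Oc1c(O)c(OC)cc(CC=C(C)C)c1OC | target

**Step count and risks**

Total steps: 9. Longest linear sequence: 9 steps (1 → 17); phloroglucinol 5 and stannane 14 enter at steps 3 and 8.

Steps most likely to fail:

1. Step 5 (Baeyer–Villiger ring expansion). The peracid may not add to C9, because the pyranone carbonyl is stabilised as a vinylogous carbonate. Under forcing, the electron-rich dimethoxy ring B of the product may be oxidised further, and migration of C9a instead of C8a would give the isomeric lactone. The fallback sets out from aldehyde 3, comes back at 12 and builds the diaryl ether by known coupling chemistry, leaving out compounds 4 to 11. Aldehyde 3 would be O-benzylated (BnBr, K2CO3, DMF) to 2-(benzyloxy)-3,6-dimethoxybenzaldehyde F1. Dakin-type Baeyer–Villiger oxidation of this electron-rich aldehyde with mCPBA in CH2Cl2 would give 2-(benzyloxy)-3,6-dimethoxyphenyl formate F2, and K2CO3 in MeOH would free 2-(benzyloxy)-3,6-dimethoxyphenol F3. Purchased methyl 2,4,6-trihydroxybenzoate would be tosylated at O4 and at one of its two equivalent ortho hydroxyls (TsCl 2 equiv, K2CO3, acetone) to methyl 6-hydroxy-2,4-bis(tosyloxy)benzoate F4. The remaining hydrogen-bonded hydroxyl would be triflated (Tf2O, pyridine, CH2Cl2) to methyl 2,4-bis(tosyloxy)-6-(trifluoromethylsulfonyloxy)benzoate F5. Palladium-catalysed C–O coupling of F3 with F5 (Pd(OAc)2, t-BuXPhos, K3PO4, toluene, 100 °C) should give methyl 6-[2-(benzyloxy)-3,6-dimethoxyphenoxy]-2,4-bis(tosyloxy)benzoate F6, since oxidative addition at the triflate ortho to the ester is expected to outpace that at the tosylates. Hydrogenolysis (H2, Pd/C, EtOAc) would then return 12.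

2. Step 8 (Stille prenylation). Allylic transposition during the tin-to-palladium transfer, or reductive elimination at the tertiary allyl terminus, would give the 1,1-dimethylallyl isomer; oxidative addition into the electron-rich bromide may also be slow. The fallback sets out from 13 and comes back at 15. Stille coupling of 13 with allyltributylstannane (Pd(PPh3)4, toluene, 110 °C), which has no such regiochemical ambiguity, would give methyl 6-(5-allyl-2-hydroxy-3,6-dimethoxyphenoxy)-2,4-bis(tosyloxy)benzoate F7. Olefin cross-metathesis of F7 with excess 2-methyl-2-butene (second-generation Grubbs catalyst, CH2Cl2, 40 °C) would then convert the allyl group into the prenyl group of 15.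

3. Step 9 (detosylation). A Smiles rearrangement is possible: the C2' phenoxide can add ipso to C6 of the still electron-poor ring A, so that ring A ends on O2' and the prenyl group comes to lie para to the ether oxygen instead of para to the free hydroxyl. A second process is O-methylation of a phenoxide by the methyl tosylate formed in the flask. The fallback sets out from 15 and comes back at 17. The C2' hydroxyl would first be capped (MOMCl, i-Pr2NEt, CH2Cl2) to give methyl 6-[3,6-dimethoxy-2-(methoxymethoxy)-5-(3-methylbut-2-en-1-yl)phenoxy]-2,4-bis(tosyloxy)benzoate F8, which has no ring B phenoxide to rearrange or to be methylated. NaOMe in MeOH would then give methyl 2,4-dihydroxy-6-[3,6-dimethoxy-2-(methoxymethoxy)-5-(3-methylbut-2-en-1-yl)phenoxy]benzoate F9, and brief treatment with dilute HCl in MeOH at rt would remove the acetal to give 17.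

**Further compounds**

F1 | step 5 | 2-(benzyloxy)-3,6-dimethoxybenzaldehyde | O=Cc1c(OCc2ccccc2)c(OC)ccc1OC
F2 | step 5 | 2-(benzyloxy)-3,6-dimethoxyphenyl formate | O=COc1c(OCc2ccccc2)c(OC)ccc1OC
F3 | step 5 | 2-(benzyloxy)-3,6-dimethoxyphenol | Oc1c(OCc2ccccc2)c(OC)ccc1OC
F4 | step 5 | methyl 6-hydroxy-2,4-bis(tosyloxy)benzoate | COC(=O)c1c(O)cc(OS(=O)(=O)c2ccc(C)cc2)cc1OS(=O)(=O)c1ccc(C)cc1
F5 | step 5 | methyl 2,4-bis(tosyloxy)-6-(trifluoromethylsulfonyloxy)benzoate | COC(=O)c1c(OS(=O)(=O)C(F)(F)F)cc(OS(=O)(=O)c2ccc(C)cc2)cc1OS(=O)(=O)c1ccc(C)cc1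
F6 | step 5 | methyl 6-[2-(benzyloxy)-3,6-dimethoxyphenoxy]-2,4-bis(tosyloxy)benzoate | COC(=O)c1c(OS(=O)(=O)c2ccc(C)cc2)cc(OS(=O)(=O)c2ccc(C)cc2)cc1Oc1c(OCc2ccccc2)c(OC)ccc1OC
F7 | step 8 | methyl 6-(5-allyl-2-hydroxy-3,6-dimethoxyphenoxy)-2,4-bis(tosyloxy)benzoate | COC(=O)c1c(OS(=O)(=O)c2ccc(C)cc2)cc(OS(=O)(=O)c2ccc(C)cc2)cc1Oc1c(O)c(OC)cc(CC=C)c1OC
F8 | step 9 | methyl 6-[3,6-dimethoxy-2-(methoxymethoxy)-5-(3-methylbut-2-en-1-yl)phenoxy]-2,4-bis(tosyloxy)benzoate | COC(=O)c1c(OS(=O)(=O)c2ccc(C)cc2)cc(OS(=O)(=O)c2ccc(C)cc2)cc1Oc1c(OCOC)c(OC)cc(CC=C(C)C)c1OC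
F9 | step 9 | methyl 2,4-dihydroxy-6-[3,6-dimethoxy-2-(methoxymethoxy)-5-(3-methylbut-2-en-1-yl)phenoxy]benzoate | COC(=O)c1c(O)cc(O)cc1Oc1c(OCOC)c(OC)cc(CC=C(C)C)c1OC
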